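**Plan**

1. Numbering: lactone O1, C2 (C=O), C3=C4, C5, C6; side chain C1'–C15' with hydroxyls on C2', C4', C6' (C2'/C6 oxygens 1,3-anti; C2'/C4'/C6' all syn).
2. Enabling feature: the segment O–C2'–C1'H2–C6(O)–C5H2–C4(sp2) is the retron of an all-cis 2,4,6-trisubstituted oxane (ring atoms O, C2', C1', C6, C5, C4). In this temporary ring the two 1,3-anti oxygens are already told apart: one is the ring oxygen, the other a free hydroxyl.
3. Retrosynthesis: cut C3=C4 and the O1–C2 ester bond (acrylate metathesis). Re-tie the C2' oxygen to C4 through a sacrificial CH2OTs carbon. Cut C1'–C2' together with O–C2' and C6–O (Prins cyclization) into a C2'–C15' aldehyde and a C1'/C6/C5/C4 homoallylic alcohol. Cut the aldehyde at C3'–C4' and C5'–C6' (two allylations) back to decanal.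
4. Forward: the chain aldehyde is built linearly; the Prins union closes the temporary oxane; acylation, then zinc fragmentation opens the oxane again; metathesis closes the lactone ring last; debenzylation ends the route.
5. Stereochemistry: C6' and C4' come from reagent-controlled allylborations. C2' and C6 both come from the Prins chair, relayed from the single carbinol centre of (S)-glycidyl tosylate, which is erased when the oxane is opened.

Key step: step 8

Remark: (+)-Ipc2B(allyl) denotes the allylborane of the (−)-α-pinene series, taken as the purchased reagent solution.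

**Route**

Step 1
Reactants: 1 decanal
Product: 3 (4S)-tridec-1-en-4-ol, via borinate ester 2 (not isolated)
Conditions: (+)-Ipc2B(allyl), Et2O, −78 °C; then NaOH, H2O2, 0 °C to rt
Reagents that add atoms: (+)-B-allyldiisopinocampheylborane, C=CCB([C@H]1C[C@H]2C[C@@H]([C@@H]1C)C2(C)C)[C@H]1C[C@H]2C[C@@H]([C@@H]1C)C2(C)C
Why: Brown allylboration through a chair Zimmerman–Traxler transition state, in which the isopinocampheyl groups direct allyl transfer to the Re face of the aldehyde and so should set C6' as S.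

Step 2
Reactants: 3 (4S)-tridec-1-en-4-ol
Product: 4 (4S)-4-(benzyloxy)tridec-1-ene
Conditions: NaH, BnBr, Bu4NI (cat.), THF, 0 °C to rt
Reagents that add atoms: benzyl bromide, BrCc1ccccc1
Why: Williamson etherification of the sodium alkoxide touches no stereocentre and installs an ether that should survive the strong acid of the key step.

Step 3
Reactants: 4 (4S)-4-(benzyloxy)tridec-1-ene
Product: 6 (3S)-3-(benzyloxy)dodecanal, via secondary ozonide 5 (not isolated)
Conditions: O3, CH2Cl2, −78 °C; then PPh3, −78 °C to rt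
Reagents that add atoms: ozone, [O-][O+]=O
Why: Ozonolysis with reductive work-up cleaves only the terminal alkene and should unveil the β-benzyloxy aldehyde, which has no stereocentre α to the carbonyl.

Step 4
Reactants: 6 (3S)-3-(benzyloxy)dodecanal
Product: 8 (4R,6S)-6-(benzyloxy)pentadec-1-en-4-ol, via borinate ester 7 (not isolated)
Conditions: (+)-Ipc2B(allyl), Et2O, −78 °C; then NaOH, H2O2, 0 °C to rt
Reagents that add atoms: (+)-B-allyldiisopinocampheylborane, C=CCB([C@H]1C[C@H]2C[C@@H]([C@@H]1C)C2(C)C)[C@H]1C[C@H]2C[C@@H]([C@@H]1C)C2(C)C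
Why: A second Brown allylboration with the same reagent (same Re-face delivery) should override the weak bias of the β-benzyloxy centre and set C4' 1,3-syn to C6'.

Step 5
Reactants: 8 (4R,6S)-6-(benzyloxy)pentadec-1-en-4-ol
Product: 9 (4R,6S)-4,6-bis(benzyloxy)pentadec-1-ene
Conditions: NaH, BnBr, Bu4NI (cat.), THF/DMF, 0 °C to rt
Reagents that add atoms: benzyl bromide, BrCc1ccccc1
Why: Williamson etherification of the secondary alkoxide proceeds without touching either stereocentre.

Step 6
Reactants: 9 (4R,6S)-4,6-bis(benzyloxy)pentadec-1-ene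
Product: 11 (3S,5S)-3,5-bis(benzyloxy)tetradecanal, via secondary ozonide 10 (not isolated)
Conditions: O3, CH2Cl2, −78 °C; then PPh3, −78 °C to rt
Reagents that add atoms: ozone, [O-][O+]=O
Why: Ozonolysis with reductive work-up should give the C2'–C15' aldehyde with both benzyl ethers intact.

Step 7
Reactants: 12 (2S)-glycidyl tosylate
Product: 13 (2S)-2-hydroxypent-4-en-1-yl 4-methylbenzenesulfonate
Conditions: CH2=CHMgBr, CuI (10 mol %), THF, −40 °C
Reagents that add atoms: vinylmagnesium bromide, C=C[Mg]Br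
Why: Copper-catalysed Grignard opening of the epoxide at its unsubstituted carbon is faster than displacement of the sulfonate and leaves the stereocentre untouched.

Step 8
Reactants: 11 (3S,5S)-3,5-bis(benzyloxy)tetradecanal; 13 (2S)-2-hydroxypent-4-en-1-yl 4-methylbenzenesulfonate
Product: 15 [(2S,4R,6R)-6-[(2S,4S)-2,4-bis(benzyloxy)tridecyl]-4-hydroxyoxan-2-yl]methyl 4-methylbenzenesulfonate (all-cis oxane), via oxanyl trifluoroacetate 14 (not isolated)
Conditions: TFA, CH2Cl2, 0 °C to rt; then K2CO3, MeOH, 0 °C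
Reagents that add atoms: trifluoroacetic acid, OC(=O)C(F)(F)F
Why: Acid condenses the aldehyde with the hydroxyl of 13 to an (E)-oxocarbenium ion; its terminal alkene attacks the C2' carbon through a chair transition state, forming the C1'–C2' bond and an oxan-4-yl cation at C6 that trifluoroacetate captures equatorially, and methanolysis then frees the C6 hydroxyl. The closest known reaction type is the trifluoroacetic acid-mediated Prins cyclization of homoallylic alcohols with aliphatic aldehydes to all-cis 2,6-disubstituted oxan-4-ols. The one ring closed, the temporary oxane (O, C2', C1', C6, C5, C4), forms by 6-endo attack of the alkene on the oxocarbenium carbon. C2' is set by the carbinol centre of 13 (the future C4), because both ring substituents sit equatorial in the chair (2,6-cis); C6 is set by the same chair through equatorial entry of the nucleophile, so the C2' and C6 oxygens come out 1,3-anti. The step needs 2,6-cis/4-equatorial selectivity without 2-oxonia-Cope side-chain exchange; the electron-withdrawing tosyloxymethyl group should secure this by destabilising the rearranged oxocarbenium ion, while benzyl ethers and the tosylate tolerate the acid.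

Step 9
Reactants: 15 all-cis oxan-4-ol tosylate
Product: 16 (2S,4R,6S)-2-[(2S,4S)-2,4-bis(benzyloxy)tridecyl]-6-[(tosyloxy)methyl]oxan-4-yl prop-2-enoate
Conditions: acryloyl chloride, Et3N, DMAP (cat.), CH2Cl2, 0 °C
Reagents that add atoms: acryloyl chloride, C=CC(=O)Cl
Why: Acylation can only occur at the C6 hydroxyl because the C2' oxygen is locked in the oxane ring, so the two oxygens of the 1,3-anti diol are differentiated without a protecting group.

Step 10
Reactants: 16 oxanyl acrylate tosylate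
Product: 18 (4S,6S,8R,10S)-8,10-bis(benzyloxy)-6-hydroxynonadec-1-en-4-yl prop-2-enoate, via primary iodide 17 (not isolated)
Conditions: NaI, 2-butanone, 70 °C; then Zn dust, AcOH, THF/H2O, 40 °C
Reagents that add atoms: none
Why: Finkelstein exchange followed by zinc-mediated reductive β-elimination of the β-alkoxy iodide (Boord-type fragmentation) should open the temporary ring, free the C2' hydroxyl, turn C4 into a vinyl carbon and erase the relay stereocentre; the acetic acid buffer protonates the zinc alkoxide to suppress acyl migration.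

Step 11
Reactants: 18 hydroxy diene acrylate
Product: 19 (6S)-6-[(2S,4R,6S)-4,6-bis(benzyloxy)-2-hydroxypentadecyl]-5,6-dihydro-2H-pyran-2-one
Conditions: second-generation Grubbs catalyst RuCl2(=CHPh)(PCy3)(SIMes) (5 mol %), CH2Cl2 (0.005 M), 40 °C
Reagents that add atoms: none
Why: Ring-closing metathesis of the acrylate with the vinyl group forms C3=C4, the six-membered ring enforces the Z geometry, and loss of ethene drives the reaction in the presence of the free hydroxyl and benzyl ethers.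

Step 12
Reactants: 19 bis(benzyl) ether lactone
Product: 20 (6S)-6-[(2S,4S,6S)-2,4,6-trihydroxypentadecyl]-5,6-dihydro-2H-pyran-2-one
Conditions: TiCl4, CH2Cl2, 0 °C; then aq. NaHCO3
Reagents that add atoms: none
Why: Lewis acid-mediated debenzylation (chloride attack on the benzylic carbon of the TiCl4-coordinated ethers) should free the C4' and C6' hydroxyls without hydrogenating the enoate or touching any stereocentre.

**Compound list**

1 | decanal | CCCCCCCCCC=O | starting material
2 | (4S)-tridec-1-en-4-yl bis[(+)-isopinocampheyl]borinate (formed in the flask) | CCCCCCCCC[C@H](OB([C@H]1C[C@H]2C[C@@H]([C@@H]1C)C2(C)C)[C@H]1C[C@H]2C[C@@H]([C@@H]1C)C2(C)C)CC=C | intermediate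
3 | (4S)-tridec-1-en-4-ol | CCCCCCCCC[C@H](O)CC=C | intermediate
4 | (4S)-4-(benzyloxy)tridec-1-ene | CCCCCCCCC[C@H](OCc1ccccc1)CC=C | intermediate
5 | 3-[(2S)-2-(benzyloxy)undecyl]-1,2,4-trioxolane (secondary ozonide of 4, both epimers at the ring carbon; formed in the flask) | CCCCCCCCC[C@H](OCc1ccccc1)CC1OCOO1 | intermediate
6 | (3S)-3-(benzyloxy)dodecanal | CCCCCCCCC[C@H](OCc1ccccc1)CC=O | intermediate
7 | (4R,6S)-6-(benzyloxy)pentadec-1-en-4-yl bis[(+)-isopinocampheyl]borinate (formed in the flask) | CCCCCCCCC[C@H](OCc1ccccc1)C[C@H](OB([C@H]1C[C@H]2C[C@@H]([C@@H]1C)C2(C)C)[C@H]1C[C@H]2C[C@@H]([C@@H]1C)C2(C)C)CC=C | intermediate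
8 | (4R,6S)-6-(benzyloxy)pentadec-1-en-4-ol | CCCCCCCCC[C@H](OCc1ccccc1)C[C@H](O)CC=C | intermediate
9 | (4R,6S)-4,6-bis(benzyloxy)pentadec-1-ene | CCCCCCCCC[C@H](OCc1ccccc1)C[C@H](OCc1ccccc1)CC=C | intermediate
10 | 3-[(2S,4S)-2,4-bis(benzyloxy)tridecyl]-1,2,4-trioxolane (secondary ozonide of 9, both epimers at the ring carbon; formed in the flask) | CCCCCCCCC[C@H](OCc1ccccc1)C[C@H](OCc1ccccc1)CC1OCOO1 | intermediate
11 | (3S,5S)-3,5-bis(benzyloxy)tetradecanal | CCCCCCCCC[C@H](OCc1ccccc1)C[C@H](OCc1ccccc1)CC=O | intermediate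
12 | (2S)-glycidyl tosylate, (2S)-oxiran-2-ylmethyl 4-methylbenzenesulfonate | Cc1ccc(cc1)S(=O)(=O)OC[C@@H]1CO1 | starting material
13 | (2S)-2-hydroxypent-4-en-1-yl 4-methylbenzenesulfonate | C=CC[C@H](O)COS(=O)(=O)c1ccc(C)cc1 | intermediate
14 | (2S,4R,6S)-2-[(2S,4S)-2,4-bis(benzyloxy)tridecyl]-6-[(tosyloxy)methyl]oxan-4-yl trifluoroacetate (all-cis; formed in the flask) | CCCCCCCCC[C@H](OCc1ccccc1)C[C@H](OCc1ccccc1)C[C@H]1C[C@@H](OC(=O)C(F)(F)F)C[C@@H](COS(=O)(=O)c2ccc(C)cc2)O1 | intermediate
15 | [(2S,4R,6R)-6-[(2S,4S)-2,4-bis(benzyloxy)tridecyl]-4-hydroxyoxan-2-yl]methyl 4-methylbenzenesulfonate (all-cis) | CCCCCCCCC[C@H](OCc1ccccc1)C[C@H](OCc1ccccc1)C[C@H]1C[C@@H](O)C[C@@H](COS(=O)(=O)c2ccc(C)cc2)O1 | intermediate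
16 | (2S,4R,6S)-2-[(2S,4S)-2,4-bis(benzyloxy)tridecyl]-6-[(tosyloxy)methyl]oxan-4-yl prop-2-enoate (all-cis) | CCCCCCCCC[C@H](OCc1ccccc1)C[C@H](OCc1ccccc1)C[C@H]1C[C@@H](OC(=O)C=C)C[C@@H](COS(=O)(=O)c2ccc(C)cc2)O1 | intermediate
17 | (2S,4R,6S)-2-[(2S,4S)-2,4-bis(benzyloxy)tridecyl]-6-(iodomethyl)oxan-4-yl prop-2-enoate (formed in the flask) | CCCCCCCCC[C@H](OCc1ccccc1)C[C@H](OCc1ccccc1)C[C@H]1C[C@@H](OC(=O)C=C)C[C@@H](CI)O1 | intermediate
18 | (4S,6S,8R,10S)-8,10-bis(benzyloxy)-6-hydroxynonadec-1-en-4-yl prop-2-enoate | CCCCCCCCC[C@H](OCc1ccccc1)C[C@H](OCc1ccccc1)C[C@H](O)C[C@@H](OC(=O)C=C)CC=C | intermediate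
19 | (6S)-6-[(2S,4R,6S)-4,6-bis(benzyloxy)-2-hydroxypentadecyl]-5,6-dihydro-2H-pyran-2-one | CCCCCCCCC[C@H](OCc1ccccc1)C[C@H](OCc1ccccc1)C[C@H](O)C[C@@H]1CC=CC(=O)O1 | intermediate
20 | (6S)-6-[(2S,4S,6S)-2,4,6-trihydroxypentadecyl]-5,6-dihydro-2H-pyran-2-one | CCCCCCCCC[C@H](O)C[C@H](O)C[C@H](O)C[C@@H]1CC=CC(=O)O1 | target

**Step count**

Total steps: 12. Longest linear sequence: 11 steps (steps 1–6 and 8–12, from decanal).

**Steps most likely to fail**

Step 8. The acid-mediated union may be diverted before ring closure by 2-oxonia-Cope exchange of side chains, loss of benzyl alcohol from the β-benzyloxy aldehyde, or capture of the oxocarbenium ion by the C6' ether oxygen. Capture at C6 may also not be fully equatorial. The fallback replaces the cyclization by iterative allylation; it sets out from 11 and comes back at 18. Allylboration of 11 with (+)-Ipc2B(allyl) would give, through the borinate F1 and oxidative work-up, the homoallylic alcohol F2, with C2' set by the reagent. Silylation (TBSOTf, 2,6-lutidine) would give the silyl ether F3. Ozonolysis through the ozonide F4 and PPh3 work-up would give the aldehyde F5. Allylboration with the enantiomeric reagent (−)-Ipc2B(allyl) would give, through the borinate F6, the 1,3-anti alcohol F7, with C6 set by the reagent. Acryloyl chloride and Et3N would give the acrylate F8, and HF·pyridine would remove the silyl group to give 18.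

Step 10. During iodide exchange and zinc treatment the acrylate may migrate to the freed C2' hydroxyl, add iodide or be reduced. The fallback builds the lactone by Z-selective olefination instead of acrylate metathesis; it sets out from 15 and comes back at 19. NaI, then Zn and AcOH, applied to 15 itself would give, through the iodo alcohol F9, the anti-diol alkene F10. 2,2-Dimethoxypropane and PPTS would give the acetonide F11. Ozonolysis through the ozonide F12 would give the aldehyde F13. Still–Gennari olefination (methyl bis(2,2,2-trifluoroethyl)phosphonoacetate, KN(SiMe3)2, 18-crown-6, THF, −78 °C) would give the (Z)-enoate F14. Acid (PPTS, MeOH, then warming) would remove the acetonide, and the C6 hydroxyl would lactonise selectively (six- rather than eight-membered ring) to 19.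

Step 12. Cleavage of the second benzyl ether may stall, or the Lewis acid and chloride may attack the unsaturated lactone. The fallback swaps the benzyl ethers for an acetonide before any alkene is present; it sets out from 15 and comes back at 20. Hydrogenolysis of 15 (H2, Pd(OH)2/C, EtOAc) would give the triol F15. 2,2-Dimethoxypropane and PPTS would tie the syn-1,3-diol as the acetonide F16 and leave the ring hydroxyl free. Acryloyl chloride and Et3N would give the acrylate F17. NaI, then Zn and AcOH, would give, through the iodide F18, the ring-opened diene F19. Metathesis with the second-generation Grubbs catalyst would give the lactone acetonide F20, and aqueous acetic acid would release 20.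

**Further compounds**

F1 | step 8 | (4R,6R,8S)-6,8-bis(benzyloxy)heptadec-1-en-4-yl bis[(+)-isopinocampheyl]borinate | CCCCCCCCC[C@H](OCc1ccccc1)C[C@H](OCc1ccccc1)C[C@H](OB([C@H]1C[C@H]2C[C@@H]([C@@H]1C)C2(C)C)[C@H]1C[C@H]2C[C@@H]([C@@H]1C)C2(C)C)CC=C
F2 | step 8 | (4R,6R,8S)-6,8-bis(benzyloxy)heptadec-1-en-4-ol | CCCCCCCCC[C@H](OCc1ccccc1)C[C@H](OCc1ccccc1)C[C@H](O)CC=C
F3 | step 8 | tert-butyldimethylsilyl ether of F2 | CCCCCCCCC[C@H](OCc1ccccc1)C[C@H](OCc1ccccc1)C[C@H](O[Si](C)(C)C(C)(C)C)CC=C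
F4 | step 8 | secondary ozonide of F3 | CCCCCCCCC[C@H](OCc1ccccc1)C[C@H](OCc1ccccc1)C[C@H](O[Si](C)(C)C(C)(C)C)CC1OCOO1
F5 | step 8 | (3S,5S,7S)-5,7-bis(benzyloxy)-3-[(tert-butyldimethylsilyl)oxy]hexadecanal | CCCCCCCCC[C@H](OCc1ccccc1)C[C@H](OCc1ccccc1)C[C@H](O[Si](C)(C)C(C)(C)C)CC=O
F6 | step 8 | bis[(−)-isopinocampheyl]borinate of F7 | CCCCCCCCC[C@H](OCc1ccccc1)C[C@H](OCc1ccccc1)C[C@H](O[Si](C)(C)C(C)(C)C)C[C@@H](OB([C@@H]1C[C@@H]2C[C@H]([C@H]1C)C2(C)C)[C@@H]1C[C@@H]2C[C@H]([C@H]1C)C2(C)C)CC=C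
F7 | step 8 | (4S,6R,8S,10S)-8,10-bis(benzyloxy)-6-[(tert-butyldimethylsilyl)oxy]nonadec-1-en-4-ol | CCCCCCCCC[C@H](OCc1ccccc1)C[C@H](OCc1ccccc1)C[C@H](O[Si](C)(C)C(C)(C)C)C[C@@H](O)CC=C
F8 | step 8 | prop-2-enoate of F7 | CCCCCCCCC[C@H](OCc1ccccc1)C[C@H](OCc1ccccc1)C[C@H](O[Si](C)(C)C(C)(C)C)C[C@@H](OC(=O)C=C)CC=C
F9 | step 10 | all-cis 2-[(2S,4S)-2,4-bis(benzyloxy)tridecyl]-6-(iodomethyl)oxan-4-ol | CCCCCCCCC[C@H](OCc1ccccc1)C[C@H](OCc1ccccc1)C[C@H]1C[C@@H](O)C[C@@H](CI)O1
F10 | step 10 | (4S,6R,8R,10S)-8,10-bis(benzyloxy)nonadec-1-ene-4,6-diol | CCCCCCCCC[C@H](OCc1ccccc1)C[C@H](OCc1ccccc1)C[C@H](O)C[C@@H](O)CC=C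
F11 | step 10 | acetonide of F10 (trans-4,6-disubstituted 2,2-dimethyl-1,3-dioxane) | CCCCCCCCC[C@H](OCc1ccccc1)C[C@H](OCc1ccccc1)C[C@H]1C[C@H](CC=C)OC(C)(C)O1
F12 | step 10 | secondary ozonide of F11 | CCCCCCCCC[C@H](OCc1ccccc1)C[C@H](OCc1ccccc1)C[C@H]1C[C@H](CC2OCOO2)OC(C)(C)O1
F13 | step 10 | aldehyde from F11 (dioxanyl acetaldehyde) | CCCCCCCCC[C@H](OCc1ccccc1)C[C@H](OCc1ccccc1)C[C@H]1C[C@H](CC=O)OC(C)(C)O1
F14 | step 10 | methyl (Z)-enoate from F13 | CCCCCCCCC[C@H](OCc1ccccc1)C[C@H](OCc1ccccc1)C[C@H]1C[C@H](C/C=C\C(=O)OC)OC(C)(C)O1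
F15 | step 12 | all-cis oxane triol tosylate (15 without benzyl groups) | CCCCCCCCC[C@H](O)C[C@H](O)C[C@H]1C[C@@H](O)C[C@@H](COS(=O)(=O)c2ccc(C)cc2)O1
F16 | step 12 | syn-diol acetonide of F15 | CCCCCCCCC[C@H]1C[C@@H](C[C@H]2C[C@@H](O)C[C@@H](COS(=O)(=O)c3ccc(C)cc3)O2)OC(C)(C)O1
F17 | step 12 | prop-2-enoate of F16 | CCCCCCCCC[C@H]1C[C@@H](C[C@H]2C[C@@H](OC(=O)C=C)C[C@@H](COS(=O)(=O)c3ccc(C)cc3)O2)OC(C)(C)O1
F18 | step 12 | primary iodide from F17 | CCCCCCCCC[C@H]1C[C@@H](C[C@H]2C[C@@H](OC(=O)C=C)C[C@@H](CI)O2)OC(C)(C)O1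
F19 | step 12 | ring-opened hydroxy diene acrylate acetonide | CCCCCCCCC[C@H]1C[C@@H](C[C@H](O)C[C@@H](OC(=O)C=C)CC=C)OC(C)(C)O1
F20 | step 12 | lactone acetonide (acetonide of 20 at C4'/C6') | CCCCCCCCC[C@H]1C[C@@H](C[C@H](O)C[C@@H]2CC=CC(=O)O2)OC(C)(C)O1
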